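The benzofuran is disconnected at the C3–C3a bond. Furan carbon C3 and its exocyclic carboxyl carbon are the C3 methylene and C4 ketone of a flavanone, whose fused benzene ring is bonded to C4 instead of C3. One hypervalent-iodine oxidation shifts that ring carbon (C4a) onto C3, so the six-membered pyranone contracts to the dihydrofuran, the C3–C3a bond forms and the ketone emerges as the C3 methyl ester. The precursor is a racemic 6-bromoflavanone with all phenols as benzyl ethers. Bromine serves a later Heck reaction, and one BCl3 debenzylation, which should spare the cinnamate alkene and the lactate esters, ends the route.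

Key step: step 5

Assumption: danshensu 12 is used as the free (R)-acid; the ring stereocentres made in steps 4 and 5 are racemic by design and erased in step 6, so the only stereocentres of the target are the two (R)-lactate carbons, which are bought in and never take part in bond making or breaking.

Step 1
Reactants: 1 1-(2,3-dihydroxyphenyl)ethanone
Product: 2 1-[3-(benzyloxy)-2-hydroxyphenyl]ethanone
Conditions: NaH (2.1 equiv), DMF, 0 °C; BnBr (1.0 equiv), 0 °C→rt; aq. HCl
Reagents that add atoms: benzyl bromide, BrCc1ccccc1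
Why: Williamson etherification of the catechol dianion should be selective because the 3-phenoxide, unlike the 2-phenoxide, is neither conjugated with nor chelated to the acetyl group and is therefore the more nucleophilic oxygen for the single equivalent of benzyl bromide.

Step 2
Reactants: 2 1-[3-(benzyloxy)-2-hydroxyphenyl]ethanone
Product: 3 1-[3-(benzyloxy)-5-bromo-2-hydroxyphenyl]ethanone
Conditions: NBS (1.05 equiv), MeCN, 0 °C→rt
Reagents that add atoms: N-bromosuccinimide, O=C1CCC(=O)N1Br
Why: Electrophilic aromatic bromination is directed by the free 2-hydroxyl group to its only open activated position, the para carbon C5 (also meta to the acetyl group), as in the bromination of o-vanillin.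

Step 3
Reactants: 3 1-[3-(benzyloxy)-5-bromo-2-hydroxyphenyl]ethanone; 4 3,4-bis(benzyloxy)benzaldehyde
Product: 5 (E)-1-[3-(benzyloxy)-5-bromo-2-hydroxyphenyl]-3-[3,4-bis(benzyloxy)phenyl]prop-2-en-1-one
Conditions: KOH (50% aq.), EtOH/THF, rt; aq. HCl
Reagents that add atoms: none
Why: Claisen–Schmidt condensation: the methyl ketone enolate adds to the non-enolisable aldehyde and E1cB dehydration gives the conjugated (E)-enone as the thermodynamic product, benzyl ethers and the aryl bromide being inert to aqueous alkali.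

Step 4
Reactants: 5 (E)-1-[3-(benzyloxy)-5-bromo-2-hydroxyphenyl]-3-[3,4-bis(benzyloxy)phenyl]prop-2-en-1-one
Product: 6 8-(benzyloxy)-2-[3,4-bis(benzyloxy)phenyl]-6-bromochroman-4-one (racemic flavanone)
Conditions: NaOAc, EtOH/THF, reflux; recovered 5 recycled
Reagents that add atoms: none
Why: Acetate-buffered intramolecular oxa-Michael addition (6-endo-trig) of the 2′-phenol to the enone closes the pyranone ring reversibly; the new C2 centre is formed racemic, which is acceptable because it is erased in step 6.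

Step 5
Reactants: 6 8-(benzyloxy)-2-[3,4-bis(benzyloxy)phenyl]-6-bromochroman-4-one (racemic)
Product: 8 methyl trans-7-(benzyloxy)-2-[3,4-bis(benzyloxy)phenyl]-5-bromo-2,3-dihydrobenzofuran-3-carboxylate (racemic), via methyl enol ether 7 (not isolated)
Conditions: PhI(OAc)2 (1.2 equiv), conc. H2SO4, HC(OMe)3, 0 °C→rt
Reagents that add atoms: trimethyl orthoformate, COC(OC)OC
Why: In acidic trimethyl orthoformate the ketone of 6 becomes methyl enol ether 7, which is attacked at C3 by the trivalent iodine electrophile on the face opposite the 2-aryl group to give a 3-iodanyl 4,4-dimethoxy intermediate. The benzo-ring carbon C4a, activated by the ring oxygen ortho to it, then migrates from C4 to C3 while iodobenzene leaves, and the dimethoxycarbenium ion left at C4 loses a methyl group to give the methyl ester. The closest known reaction type is the hypervalent-iodine oxidative ring contraction of flavanones, a semipinacol-type 1,2-aryl shift. The five-membered ring arises by contraction and not by end-to-end cyclisation: the C3–C3a bond forms in a suprafacial 1,2-shift through a phenonium-type bridged transition state, formally a 3-exo-tet displacement of iodobenzene at C3 by the ipso carbon. The new C3 centre is set by substrate control from C2, since iodine enters anti to the equatorial 2-aryl group and the shift inverts C3, which places the ester trans to the aryl group (also the more stable isomer). The step needs benzo-ring migration to outrun 2,3-shift of the electron-rich 2-aryl group and elimination to the flavone; the half-chair with equatorial 2-aryl and equatorial C3–iodine bonds aligns only the C4–C4a bond anti-periplanar to the leaving group, and near-stoichiometric oxidant at or below room temperature limits over-oxidation and acidolysis of the benzyl ethers.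

Step 6
Reactants: 8 methyl trans-7-(benzyloxy)-2-[3,4-bis(benzyloxy)phenyl]-5-bromo-2,3-dihydrobenzofuran-3-carboxylate (racemic)
Product: 9 methyl 7-(benzyloxy)-2-[3,4-bis(benzyloxy)phenyl]-5-bromobenzofuran-3-carboxylate
Conditions: DDQ (2 equiv), 1,4-dioxane, reflux
Reagents that add atoms: none
Why: DDQ dehydrogenation: hydride abstraction from C2, which is benzylic, α to oxygen and stabilised by the dialkoxyphenyl group, followed by loss of the acidic C3 proton aromatises the furan ring, while aryl benzyl ethers (unlike 4-methoxybenzyl ethers) are not oxidised at a useful rate.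

Step 7
Reactants: 9 methyl 7-(benzyloxy)-2-[3,4-bis(benzyloxy)phenyl]-5-bromobenzofuran-3-carboxylate
Product: 10 methyl 7-(benzyloxy)-2-[3,4-bis(benzyloxy)phenyl]-5-[(E)-3-methoxy-3-oxoprop-1-en-1-yl]benzofuran-3-carboxylate
Conditions: methyl acrylate (3 equiv), Pd(OAc)2 (5 mol %), P(o-tol)3 (10 mol %), Et3N, DMF, 100 °C
Reagents that add atoms: methyl acrylate, C=CC(=O)OC
Why: Mizoroki–Heck reaction: oxidative addition of the aryl bromide to zerovalent palladium, syn-insertion of the acrylate and syn-β-hydride elimination give the (E)-cinnamate, and no other group in 9 reacts with palladium under these conditions.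

Step 8
Reactants: 10 methyl 7-(benzyloxy)-2-[3,4-bis(benzyloxy)phenyl]-5-[(E)-3-methoxy-3-oxoprop-1-en-1-yl]benzofuran-3-carboxylate
Product: 11 7-(benzyloxy)-2-[3,4-bis(benzyloxy)phenyl]-5-[(E)-2-carboxyethenyl]benzofuran-3-carboxylic acid
Conditions: KOH, THF/MeOH/H2O, 65 °C; aq. HCl
Reagents that add atoms: potassium hydroxide (aqueous; supplies the new carboxyl oxygen), [OH-].[K+]
Why: Saponification of both methyl esters; the hindered C3 ester needs heat, which the benzyl ethers, the benzofuran and the cinnamate double bond tolerate.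

Step 9
Reactants: 12 (R)-3-(3,4-dihydroxyphenyl)lactic acid (danshensu)
Product: 13 benzyl (2R)-3-[3,4-bis(benzyloxy)phenyl]-2-hydroxypropanoate
Conditions: BnBr (3.3 equiv), K2CO3, DMF, rt, argon
Reagents that add atoms: benzyl bromide, BrCc1ccccc1
Why: Carbonate-mediated O-alkylation (Williamson) benzylates the carboxylate and both phenoxides, while the secondary alcohol, which K2CO3 does not deprotonate, stays free and the (R) centre is untouched.

Step 10
Reactants: 11 7-(benzyloxy)-2-[3,4-bis(benzyloxy)phenyl]-5-[(E)-2-carboxyethenyl]benzofuran-3-carboxylic acid; 13 benzyl (2R)-3-[3,4-bis(benzyloxy)phenyl]-2-hydroxypropanoate (2.3 equiv)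
Product: 15 nona-O-benzyl schizotenuin A (seven phenols as benzyl ethers, both lactate carboxyls as benzyl esters; R,R; E), via bis(acid chloride) 14 (not isolated)
Conditions: (COCl)2, DMF (cat.), CH2Cl2, 0 °C→rt, evaporate; 13, Et3N, DMAP, CH2Cl2, 0 °C→rt
Reagents that add atoms: none
Why: Nucleophilic acyl substitution via the acid chlorides with DMAP catalysis overcomes the low nucleophilicity of the α-hydroxy ester and the hindrance at C3; neither acyl chloride can form a ketene, and the C–O bond at each (R) centre is not broken, so configuration is retained.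

Step 11
Reactants: 15 nona-O-benzyl schizotenuin A
Product: 16 schizotenuin A
Conditions: BCl3 (excess), C6HMe5, CH2Cl2, −78→0 °C; H2O/THF quench
Reagents that add atoms: none
Why: BCl3-mediated debenzylation with pentamethylbenzene as a non-basic benzyl-cation scavenger (Friedel–Crafts capture) should cleave all seven aryl benzyl ethers and both benzyl esters without reducing the cinnamate alkene, and the two lactate ester links survive because their α-carbonyl secondary carbons cannot ionise; both stereocentres are untouched.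

Compound list
1 | 1-(2,3-dihydroxyphenyl)ethanone | CC(=O)c1cccc(O)c1O | starting material
2 | 1-[3-(benzyloxy)-2-hydroxyphenyl]ethanone | CC(=O)c1cccc(OCc2ccccc2)c1O | intermediate
3 | 1-[3-(benzyloxy)-5-bromo-2-hydroxyphenyl]ethanone | CC(=O)c1cc(Br)cc(OCc2ccccc2)c1O | intermediate
4 | 3,4-bis(benzyloxy)benzaldehyde | O=Cc1ccc(OCc2ccccc2)c(OCc2ccccc2)c1 | starting material
5 | (E)-1-[3-(benzyloxy)-5-bromo-2-hydroxyphenyl]-3-[3,4-bis(benzyloxy)phenyl]prop-2-en-1-one | O=C(/C=C/c1ccc(OCc2ccccc2)c(OCc2ccccc2)c1)c1cc(Br)cc(OCc2ccccc2)c1O | intermediate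
6 | 8-(benzyloxy)-2-[3,4-bis(benzyloxy)phenyl]-6-bromochroman-4-one (racemic) | O=C1CC(c3ccc(OCc4ccccc4)c(OCc4ccccc4)c3)Oc2c1cc(Br)cc2OCc1ccccc1 | intermediate
7 | 8-(benzyloxy)-2-[3,4-bis(benzyloxy)phenyl]-6-bromo-4-methoxy-2H-chromene (racemic methyl enol ether) | COC1=CC(c3ccc(OCc4ccccc4)c(OCc4ccccc4)c3)Oc2c1cc(Br)cc2OCc1ccccc1 | intermediate (not isolated)
8 | methyl trans-7-(benzyloxy)-2-[3,4-bis(benzyloxy)phenyl]-5-bromo-2,3-dihydrobenzofuran-3-carboxylate (racemic; 2R,3R enantiomer drawn) | c1ccccc1COc1cc(Br)cc2c1O[C@@H](c1ccc(OCc3ccccc3)c(OCc3ccccc3)c1)[C@@H]2C(=O)OC | intermediate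
9 | methyl 7-(benzyloxy)-2-[3,4-bis(benzyloxy)phenyl]-5-bromobenzofuran-3-carboxylate | COC(=O)c1c(-c2ccc(OCc3ccccc3)c(OCc3ccccc3)c2)oc2c(OCc3ccccc3)cc(Br)cc12 | intermediate
10 | methyl 7-(benzyloxy)-2-[3,4-bis(benzyloxy)phenyl]-5-[(E)-3-methoxy-3-oxoprop-1-en-1-yl]benzofuran-3-carboxylate | COC(=O)/C=C/c1cc(OCc2ccccc2)c2oc(-c3ccc(OCc4ccccc4)c(OCc4ccccc4)c3)c(C(=O)OC)c2c1 | intermediate
11 | 7-(benzyloxy)-2-[3,4-bis(benzyloxy)phenyl]-5-[(E)-2-carboxyethenyl]benzofuran-3-carboxylic acid | OC(=O)/C=C/c1cc(OCc2ccccc2)c2oc(-c3ccc(OCc4ccccc4)c(OCc4ccccc4)c3)c(C(=O)O)c2c1 | intermediate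
12 | (R)-3-(3,4-dihydroxyphenyl)lactic acid (danshensu) | O[C@H](Cc1ccc(O)c(O)c1)C(=O)O | starting material
13 | benzyl (2R)-3-[3,4-bis(benzyloxy)phenyl]-2-hydroxypropanoate | O[C@H](Cc1ccc(OCc2ccccc2)c(OCc2ccccc2)c1)C(=O)OCc1ccccc1 | intermediate
14 | 7-(benzyloxy)-2-[3,4-bis(benzyloxy)phenyl]-5-[(E)-3-chloro-3-oxoprop-1-en-1-yl]benzofuran-3-carbonyl chloride | O=C(Cl)/C=C/c1cc(OCc2ccccc2)c2oc(-c3ccc(OCc4ccccc4)c(OCc4ccccc4)c3)c(C(=O)Cl)c2c1 | intermediate (not isolated)
15 | nona-O-benzyl schizotenuin A: benzofuran 3-carboxylate and 5-(E)-propenoate both esterified with 13 through its (R)-hydroxyl | O=C(/C=C/c1cc(OCc4ccccc4)c2oc(-c3ccc(OCc4ccccc4)c(OCc4ccccc4)c3)c(C(=O)O[C@H](Cc3ccc(OCc4ccccc4)c(OCc4ccccc4)c3)C(=O)OCc3ccccc3)c2c1)O[C@H](Cc1ccc(OCc2ccccc2)c(OCc2ccccc2)c1)C(=O)OCc1ccccc1 | intermediate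
16 | schizotenuin A | O=C(/C=C/c1cc(O)c2oc(-c3ccc(O)c(O)c3)c(C(=O)O[C@H](Cc3ccc(O)c(O)c3)C(=O)O)c2c1)O[C@H](Cc1ccc(O)c(O)c1)C(=O)O | target

Total step count: 11. Longest linear sequence: 10 steps (steps 1–8, 10 and 11, from compound 1).

Steps most likely to fail

Step 5. The benzo-ring shift may be overtaken by migration of the electron-rich 2-aryl group or by elimination to the flavone, and the strongly acidic oxidising medium may strip benzyl ethers. The fallback keeps the same ring contraction but reaches it by a Wolff rearrangement, without acid or oxidant. It sets out from 6. C-Trifluoroacetylation of the lithium enolate (LiHMDS, THF, −78 °C; CF3CO2CH2CF3, kept cold to suppress retro-oxa-Michael opening) should give 8-(benzyloxy)-2-[3,4-bis(benzyloxy)phenyl]-6-bromo-3-(trifluoroacetyl)chroman-4-one F1. Detrifluoroacetylative diazo transfer (MsN3, Et3N, MeCN/H2O) should give the 3-diazochroman-4-one F2. Irradiation at 365 nm in MeOH/THF should expel dinitrogen with migration of C4a to C3 to give the ring-contracted ketene F3, which methanol traps as ester 8 together with its cis epimer F4. The epimer mixture is dehydrogenated with DDQ as in step 6, so the fallback comes back to the route at 9.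

Step 10. Acylation at the hindered C3 acid chloride by the poorly nucleophilic α-hydroxy ester may stall at mono-ester stage, and prolonged exposure to base may erode the lactate configuration. The fallback forms the cinnamate C–C bond last instead of its C–O bond. It sets out from 9. Saponification (KOH, aq. THF/MeOH, 65 °C) gives 7-(benzyloxy)-2-[3,4-bis(benzyloxy)phenyl]-5-bromobenzofuran-3-carboxylic acid F5. (COCl)2 with catalytic DMF gives its acid chloride F6, which acylates 13 (Et3N, DMAP, CH2Cl2) to the bromo mono-lactate ester F7. Separately 13 and acryloyl chloride (Et3N, CH2Cl2, 0 °C) give benzyl (2R)-2-(acryloyloxy)-3-[3,4-bis(benzyloxy)phenyl]propanoate F8. Heck coupling of F7 with F8 (Pd(OAc)2, P(o-tol)3, Et3N, DMF, 90 °C) comes back to the route at 15.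

Step 11. Cleavage of the two benzyl esters may lag behind that of the aryl ethers, and the warming needed to finish it may bring C-benzylation of the catechol rings or scission of the lactate ester links. The fallback moves the carboxyl protection to allyl and unmasks in two mild stages. It sets out from 13 (with 11 converted into 14 as in step 10). Ti(OiPr)4-catalysed transesterification of 13 in allyl alcohol gives allyl (2R)-3-[3,4-bis(benzyloxy)phenyl]-2-hydroxypropanoate F9. Esterification of 14 with F9 (Et3N, DMAP) gives the hepta-O-benzyl diallyl ester F10. Pd(PPh3)4 (zerovalent palladium) with morpholine in THF removes both allyl groups by Tsuji–Trost deallylation to give the hepta-O-benzyl diacid F11. BCl3/C6HMe5 at −78 °C, where only aryl benzyl ethers have to ionise, then comes back to the route at 16.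

Further compounds
F1 | step 5 | 8-(benzyloxy)-2-[3,4-bis(benzyloxy)phenyl]-6-bromo-3-(trifluoroacetyl)chroman-4-one (racemic) | O=C1C(C(=O)C(F)(F)F)C(c3ccc(OCc4ccccc4)c(OCc4ccccc4)c3)Oc2c1cc(Br)cc2OCc1ccccc1
F2 | step 5 | 8-(benzyloxy)-2-[3,4-bis(benzyloxy)phenyl]-6-bromo-3-diazochroman-4-one (racemic) | O=C1C(=[N+]=[N-])C(c3ccc(OCc4ccccc4)c(OCc4ccccc4)c3)Oc2c1cc(Br)cc2OCc1ccccc1
F3 | step 5 | [7-(benzyloxy)-2-[3,4-bis(benzyloxy)phenyl]-5-bromobenzofuran-3(2H)-ylidene]methanone (racemic ketene) | O=C=C1c2cc(Br)cc(OCc3ccccc3)c2OC1c1ccc(OCc2ccccc2)c(OCc2ccccc2)c1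
F4 | step 5 | methyl cis-7-(benzyloxy)-2-[3,4-bis(benzyloxy)phenyl]-5-bromo-2,3-dihydrobenzofuran-3-carboxylate (racemic; 2R,3S enantiomer drawn) | c1ccccc1COc1cc(Br)cc2c1O[C@@H](c1ccc(OCc3ccccc3)c(OCc3ccccc3)c1)[C@H]2C(=O)OC
F5 | step 10 | 7-(benzyloxy)-2-[3,4-bis(benzyloxy)phenyl]-5-bromobenzofuran-3-carboxylic acid | OC(=O)c1c(-c2ccc(OCc3ccccc3)c(OCc3ccccc3)c2)oc2c(OCc3ccccc3)cc(Br)cc12
F6 | step 10 | 7-(benzyloxy)-2-[3,4-bis(benzyloxy)phenyl]-5-bromobenzofuran-3-carbonyl chloride | ClC(=O)c1c(-c2ccc(OCc3ccccc3)c(OCc3ccccc3)c2)oc2c(OCc3ccccc3)cc(Br)cc12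
F7 | step 10 | benzyl (2R)-3-[3,4-bis(benzyloxy)phenyl]-2-({7-(benzyloxy)-2-[3,4-bis(benzyloxy)phenyl]-5-bromobenzofuran-3-carbonyl}oxy)propanoate | O=C(O[C@H](Cc1ccc(OCc2ccccc2)c(OCc2ccccc2)c1)C(=O)OCc1ccccc1)c1c(-c2ccc(OCc3ccccc3)c(OCc3ccccc3)c2)oc2c(OCc3ccccc3)cc(Br)cc12
F8 | step 10 | benzyl (2R)-2-(acryloyloxy)-3-[3,4-bis(benzyloxy)phenyl]propanoate | C=CC(=O)O[C@H](Cc1ccc(OCc2ccccc2)c(OCc2ccccc2)c1)C(=O)OCc1ccccc1
F9 | step 11 | allyl (2R)-3-[3,4-bis(benzyloxy)phenyl]-2-hydroxypropanoate | O[C@H](Cc1ccc(OCc2ccccc2)c(OCc2ccccc2)c1)C(=O)OCC=C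
F10 | step 11 | hepta-O-benzyl schizotenuin A diallyl ester | O=C(/C=C/c1cc(OCc4ccccc4)c2oc(-c3ccc(OCc4ccccc4)c(OCc4ccccc4)c3)c(C(=O)O[C@H](Cc3ccc(OCc4ccccc4)c(OCc4ccccc4)c3)C(=O)OCC=C)c2c1)O[C@H](Cc1ccc(OCc2ccccc2)c(OCc2ccccc2)c1)C(=O)OCC=C
F11 | step 11 | hepta-O-benzyl schizotenuin A (free diacid) | O=C(/C=C/c1cc(OCc4ccccc4)c2oc(-c3ccc(OCc4ccccc4)c(OCc4ccccc4)c3)c(C(=O)O[C@H](Cc3ccc(OCc4ccccc4)c(OCc4ccccc4)c3)C(=O)O)c2c1)O[C@H](Cc1ccc(OCc2ccccc2)c(OCc2ccccc2)c1)C(=O)O
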